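**Retrosynthetic overview**

1. Last disconnection: the O1–C2 bond of the acetoxy-oxepane (ring D; squalene-type locants, primes for the ketone half). Forward, a catalyst-controlled epoxidation of the C2=C3 alkene and 7-endo opening by the C7 hydroxyl set C3 and close ring D; only acetylation follows. Enabling feature: the O1–C2(CH3)2–C3(O) segment of ring D lying against the trans C6(CH3)/C7(O) edge of cyclohexane ring C. C2 is the tertiary end of a 2,2-dimethyl epoxide and draws the C7 oxygen into the seven-membered mode.
2. Both perhydrobenzoxepine halves share one carbon skeleton and one absolute sense at C6/C7 and C6'/C7'. Both are cut from (S)-Wieland–Miescher ketone: its enone ring is cleaved (ozonolysis/periodate) into a trans-fused lactol acetal, a temporary ring that protects O7, stores C3–C5 as a masked aldehyde and locks the cyclohexanone chair.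
3. Ketone half (rings A, B): C10' methylation, C11' methylenation, isopropylidene Wittig, epoxidation/7-endo closure of ring A, face-selective spiro-epoxidation at C11', opening by PhSCH2Li (brings C12).
4. Union: the C12 alkyllithium from reductive lithiation adds to the alkoxymethylidene ketone of the second acetal (C11–C12 bond); transposition to the enal and a diazene retro-ene give C10=CH2 and the C11 hydrogen.
5. Ring order: B and C (from the starting material) → A → D.

Key step: step 21

Remark: locants C2–C12 and C2'–C12' follow squalene-type numbering of the two halves (C2 = C(CH3)2, C3 = oxygenated carbon, C6 = ring-fusion C–CH3, C7 = CH–O, C10 = carbon bearing =CH2 or CH3, C11 = ring carbon bearing the linker C12); anomeric mixtures are drawn as the axial anomer, and both anomers serve alike.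

**Route**

Step 1
Reactants: 1 (S)-Wieland–Miescher ketone
Product: 2 (1S,8aS)-8a-methyl-octahydronaphthalene-1,6-diol
Conditions: NaBH4 (excess), CeCl3·7H2O, MeOH, −78 → 0 °C
Reagents that add atoms: none
Why: Luche-type borohydride reduction of both carbonyls, in which hydride reaches the saturated C1 ketone from the face opposite the angular methyl, so that the new hydroxyl (later O7 and O7') is cis to CH3 and trans to the ring carbon that becomes the side chain; the allylic carbinol configuration is irrelevant because that carbon becomes the lactol carbon next.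

Step 2
Reactants: 2 (1S,8aS)-8a-methyl-octahydronaphthalene-1,6-diol
Product: 3 keto lactol
Conditions: O3, CH2Cl2/MeOH, −78 °C; Me2S, −78 → 23 °C; then NaIO4, THF/H2O, 23 °C
Reagents that add atoms: ozone [O-][O+]=O
Why: Ozonolysis of the trisubstituted alkene gives the ring ketone and an α-hydroxy aldehyde, which periodate cleaves with loss of one carbon as formic acid; the new aldehyde is trapped by the C1 hydroxyl as a trans-fused δ-lactol and no stereocenter is touched.

Step 3
Reactants: 3 keto lactol
Product: 4 keto acetal
Conditions: MeOH, PPTS (cat.), 23 °C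
Reagents that add atoms: methanol CO
Why: Fischer-type acetalisation under anomeric control should give mainly the axial methyl acetal; this temporary tetrahydropyran ring protects O7, masks the C3 aldehyde and locks the cyclohexanone in one chair.

Step 4
Reactants: 4 keto acetal
Product: 5 methyl ketone acetal
Conditions: LiN(i-Pr)2, THF, −78 °C; MeI, −78 → 0 °C; then NaOMe (cat.), MeOH, 23 °C
Reagents that add atoms: iodomethane CI
Why: Enolate alkylation at the only enolisable α-carbon (C10'), followed by base equilibration, should place the new methyl equatorial (10'S), because the axial epimer suffers a 1,3-diaxial clash with the angular methyl.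

Step 5
Reactants: 5 methyl ketone acetal
Product: 6 methylidene acetal
Conditions: Ph3PCH3Br, KOt-Bu, toluene, 90 °C
Reagents that add atoms: methyltriphenylphosphonium bromide C[P+](c1ccccc1)(c1ccccc1)c1ccccc1.[Br-]
Why: Wittig methylenation of the hindered ketone under forcing conditions installs C12' as a methylidene group, while C10' stays at its thermodynamic configuration.

Step 6
Reactants: 6 methylidene acetal
Product: 7 methylidene lactol
Conditions: AcOH/THF/H2O (3:1:1), 45 °C
Reagents that add atoms: water O
Why: Mild acetal hydrolysis releases the lactol without isomerising the 1,1-disubstituted alkene.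

Step 7
Reactants: 7 methylidene lactol
Product: 8 ring B dienol
Conditions: i-PrPPh3I, n-BuLi, THF, 0 → 23 °C
Reagents that add atoms: isopropyltriphenylphosphonium iodide CC(C)[P+](c1ccccc1)(c1ccccc1)c1ccccc1.[I-]
Why: Wittig olefination of the lactol through its open hydroxy aldehyde form adds C2' with its two methyls and frees the C7' hydroxyl; no stereocenter is formed.

Step 8
Reactants: 8 ring B dienol
Product: 10 ring A/B oxepanol, via ring B epoxy alcohol 9 (not isolated)
Conditions: D-fructose-derived Shi ketone (30 mol%), KHSO5 (as 2KHSO5·KHSO4·K2SO4), K2CO3, Bu4NHSO4, MeCN/dimethoxymethane/aq. buffer, 0 °C; then CSA (cat.), CH2Cl2, −20 → 0 °C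
Reagents that add atoms: potassium peroxymonosulfate [K+].[O-]S(=O)(=O)OO
Why: Shi epoxidation should pick the trisubstituted alkene over the hindered methylidene group, and the C7' hydroxyl then opens the protonated epoxide at its tertiary carbon (7-endo) to close ring A trans-fused; the catalyst-set C3' configuration (3'R) only keeps the series as single diastereomers and is erased at step 18.

Step 9
Reactants: 10 ring A/B oxepanol
Product: 11 ring A/B silyl ether
Conditions: TBSOTf, 2,6-lutidine, CH2Cl2, 0 °C
Reagents that add atoms: tert-butyldimethylsilyl trifluoromethanesulfonate CC(C)(C)[Si](C)(C)OS(=O)(=O)C(F)(F)F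
Why: Silylation of the hindered secondary alcohol protects the C3' oxygen through the organolithium chemistry that follows.

Step 10
Reactants: 11 ring A/B silyl ether
Product: 12 spiro-epoxide
Conditions: mCPBA, NaHCO3, CH2Cl2, 0 °C
Reagents that add atoms: 3-chloroperoxybenzoic acid OOC(=O)c1cccc(Cl)c1
Why: Prilezhaev epoxidation should occur on the face of the methylidene group opposite the axial C6' methyl on the adjacent carbon, which places the oxirane oxygen axial and C12' equatorial, the C11' configuration of the target (11'S).

Step 11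
Reactants: 12 spiro-epoxide
Product: 13 hydroxy sulfide
Conditions: PhSCH3, n-BuLi, DABCO, THF, 0 °C; then 12, 0 → 40 °C
Reagents that add atoms: thioanisole CSc1ccccc1
Why: SN2 opening of the 2,2-disubstituted epoxide at its CH2 carbon by the small carbanion PhSCH2Li gives the tertiary alcohol with C11' untouched and adds linker carbon C12 as a latent carbanion.

Step 12
Reactants: 4 keto acetal
Product: 14 hydroxymethylidene ketone
Conditions: NaH, HCO2Et, EtOH (cat.), THF, 0 → 23 °C; aq. HCl work-up
Reagents that add atoms: ethyl formate CCOC=O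
Why: Claisen formylation at the only enolisable α-carbon (C10) introduces the carbon that becomes the C10 methylidene group.

Step 13
Reactants: 14 hydroxymethylidene ketone
Product: 15 isopropoxymethylidene ketone
Conditions: 2-iodopropane, K2CO3, DMF, 23 °C
Reagents that add atoms: 2-iodopropane CC(C)I
Why: O-alkylation of the vinylogous acid gives a non-enolisable vinylogous ester that is set up for 1,2-addition and carbonyl transposition.

Step 14
Reactants: 13 hydroxy sulfide; 15 isopropoxymethylidene ketone
Product: 18 enal, via alkyllithium 16 (not isolated), via carbinol adduct 17 (not isolated)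
Conditions: 13, n-BuLi (1 equiv), THF, −78 °C; Li 4,4'-di-tert-butylbiphenylide (2.2 equiv), −78 °C; CeCl3, −78 °C; then 15, −78 → −40 °C; then 1 M HCl, THF, 0 °C (brief)
Reagents that add atoms: water O
Why: Reductive lithiation of the phenyl thioether gives the γ-oxido primary alkyllithium, which as its organocerium derivative adds 1,2 to the non-enolisable ketone, and acid then ionises the tertiary allylic alcohol and hydrolyses the enol ether (Stork–Danheiser-type transposition) to the tetrasubstituted enal, so that the C11–C12 bond joining the halves is made without any stereochemical demand.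

Step 15
Reactants: 18 enal
Product: 19 allylic alcohol
Conditions: NaBH4, CeCl3·7H2O, MeOH, −20 °C
Reagents that add atoms: none
Why: Luche 1,2-reduction of the enal gives the primary allylic alcohol and leaves the acetal and silyl ether alone.

Step 16
Reactants: 19 allylic alcohol
Product: 21 coupled methylidene acetal, via allylic diazene 20 (not isolated)
Conditions: 2-nitrobenzenesulfonylhydrazide, PPh3, diethyl azodicarboxylate, THF, −30 → 23 °C
Reagents that add atoms: none
Why: Mitsunobu N-alkylation of the sulfonylhydrazide, loss of sulfinic acid and retro-ene loss of N2 from the allylic diazene move the double bond to C10=CH2 and deliver hydrogen to C11; in the half-chair locked by the trans-fused acetal ring the face of C11 syn to the pseudoaxial C6 methyl is shielded, so hydrogen should arrive anti to it (axial) and C12 should end equatorial (11R).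

Step 17
Reactants: 21 coupled methylidene acetal
Product: 22 coupled alcohol
Conditions: Bu4NF, THF, 50 °C
Reagents that add atoms: none
Why: Fluoride-mediated desilylation frees the C3' hydroxyl as the only secondary alcohol of the molecule.

Step 18
Reactants: 22 coupled alcohol
Product: 23 coupled ketone acetal
Conditions: Dess–Martin periodinane, NaHCO3, CH2Cl2, 23 °C
Reagents that add atoms: none
Why: Dess–Martin oxidation of the single secondary alcohol gives the ring A ketone; the tertiary alcohol, the acetal and the methylidene group are inert.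

Step 19
Reactants: 23 coupled ketone acetal
Product: 24 coupled lactol
Conditions: AcOH/THF/H2O (3:1:1), 45 °C
Reagents that add atoms: water O
Why: Mild acetal hydrolysis opens the temporary ring to the lactol without engaging the methylidene group or the tertiary alcohol.

Step 20
Reactants: 24 coupled lactol
Product: 25 alkene diol
Conditions: i-PrPPh3I, n-BuLi (excess ylide), THF, 0 → 23 °C
Reagents that add atoms: isopropyltriphenylphosphonium iodide CC(C)[P+](c1ccccc1)(c1ccccc1)c1ccccc1.[I-]
Why: Wittig olefination of the lactol adds C2 with its two methyls and frees the C7 hydroxyl, while the hindered α,α-dimethyl ketone of ring A is spared.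

Step 21
Reactants: 25 alkene diol
Product: 27 (3R)-alcohol, via epoxy diol 26 (not isolated)
Conditions: D-fructose-derived Shi ketone (30 mol%), KHSO5 (as 2KHSO5·KHSO4·K2SO4), K2CO3, Bu4NHSO4, MeCN/dimethoxymethane/aq. buffer, 0 °C; then CSA (cat.), CH2Cl2, −40 → 0 °C
Reagents that add atoms: potassium peroxymonosulfate [K+].[O-]S(=O)(=O)OO
Why: The dioxirane formed from the D-fructose-derived ketone and KHSO5 should epoxidise the electron-rich trisubstituted C2=C3 alkene of 25 (Shi asymmetric epoxidation) in preference to the hindered 1,1-disubstituted C10 methylidene group, and its spiro transition state delivers oxygen to the face that gives the (3R)-epoxide 26. CSA then protonates the epoxide and the C7 hydroxyl opens it at the tertiary carbon C2, so that C3 keeps its configuration and becomes the carbinol carbon. The closest known reaction type is the acid-mediated, methyl-directed endo cyclisation of hydroxy trisubstituted epoxides used in biomimetic oxepane syntheses. Ring D closes in the 7-endo-tet mode through the O1–C2 bond and is trans-fused because the C7 oxygen and the C6 side chain are already trans-diequatorial on ring C. The one new stereocenter, C3, is controlled by the catalyst (reagent control, remote from the substrate stereocenters). The step needs regioselectivity for C2 over C3 (6-exo-tet), which the gem-dimethyl carbon C2 secures by carrying the positive charge of the protonated epoxide and the weakly nucleophilic neopentyl-type C7 hydroxyl reinforces by making the transition state late; the ketone, the tertiary alcohol and the methylidene group should not be engaged by catalytic CSA at low temperature.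

Step 22
Reactants: 27 (3R)-alcohol
Product: 28 target
Conditions: Ac2O, pyridine, DMAP (cat.), CH2Cl2, 0 → 23 °C
Reagents that add atoms: acetic anhydride CC(=O)OC(C)=O
Why: DMAP-catalysed acylation of the only secondary alcohol; the tertiary C11' alcohol is too hindered to react under these conditions.

**Compound list**

1 | (S)-Wieland–Miescher ketone, (S)-8a-methyl-3,4,8,8a-tetrahydronaphthalene-1,6(2H,7H)-dione | C[C@]12CCC(=O)C=C1CCCC2=O | starting material
2 | (1S,8aS)-8a-methyl-1,2,3,4,6,7,8,8a-octahydronaphthalene-1,6-diol (1-OH cis to the angular CH3; both C6 epimers) | C[C@]12CCC(O)C=C1CCC[C@@H]2O | intermediate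
3 | keto lactol, (4aR,8aS)-2-hydroxy-4a-methyloctahydro-5H-chromen-5-one (trans-fused, both anomers) | O=C1CCC[C@@H]2OC(O)CC[C@]21C | intermediate
4 | keto acetal, (2R,4aR,8aS)-2-methoxy-4a-methyloctahydro-5H-chromen-5-one (trans-fused, OCH3 axial) | O=C1CCC[C@@H]2O[C@@H](OC)CC[C@]21C | intermediate
5 | methyl ketone acetal, (2R,4aR,6S,8aS)-2-methoxy-4a,6-dimethyloctahydro-5H-chromen-5-one (6-CH3 equatorial) | O=C1[C@@H](C)CC[C@@H]2O[C@@H](OC)CC[C@]21C | intermediate
6 | methylidene acetal, (2R,4aS,6S,8aS)-2-methoxy-4a,6-dimethyl-5-methylideneoctahydro-2H-chromene | C=C1[C@@H](C)CC[C@@H]2O[C@@H](OC)CC[C@]21C | intermediate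
7 | methylidene lactol, (4aS,6S,8aS)-4a,6-dimethyl-5-methylideneoctahydro-2H-chromen-2-ol (both anomers) | C=C1[C@@H](C)CC[C@@H]2OC(O)CC[C@]21C | intermediate
8 | ring B dienol, (1S,2S,4S)-2,4-dimethyl-3-methylidene-2-(4-methylpent-3-en-1-yl)cyclohexan-1-ol | C=C1[C@@H](C)CC[C@H](O)[C@@]1(C)CCC=C(C)C | intermediate
9 | ring B epoxy alcohol, (1S,2S,4S)-2-{2-[(2R)-3,3-dimethyloxiran-2-yl]ethyl}-2,4-dimethyl-3-methylidenecyclohexan-1-ol | C=C1[C@@H](C)CC[C@H](O)[C@@]1(C)CC[C@H]2OC2(C)C | intermediate (not isolated)
10 | ring A/B oxepanol, (3R)-2,2,5a,7-tetramethyl-6-methylidenedecahydro-1-benzoxepin-3-ol (trans-fused, 5a-CH3 axial, 7-CH3 equatorial) | C=C1[C@@H](C)CC[C@@H]2OC(C)(C)[C@H](O)CC[C@]21C | intermediate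
11 | ring A/B silyl ether, 3-O-tert-butyldimethylsilyl ether of 10 | C=C1[C@@H](C)CC[C@@H]2OC(C)(C)[C@H](O[Si](C)(C)C(C)(C)C)CC[C@]21C | intermediate
12 | spiro-epoxide, 11 with the methylidene group converted into a spiro-oxirane at C11' (oxirane O axial, anti to the C6' methyl; CH2 = C12' equatorial) | C1O[C@]12[C@@H](C)CC[C@@H]3OC(C)(C)[C@H](O[Si](C)(C)C(C)(C)C)CC[C@]32C | intermediate
13 | hydroxy sulfide, C11' tertiary alcohol (OH axial) carrying CH2CH2SPh (C12', C12) equatorial, otherwise as 11 | c1ccccc1SCC[C@]1(O)[C@@H](C)CC[C@@H]2OC(C)(C)[C@H](O[Si](C)(C)C(C)(C)C)CC[C@]21C | intermediate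
14 | hydroxymethylidene ketone, (Z)-6-(hydroxymethylidene) derivative of 4 | O=C1/C(=C\O)CC[C@@H]2O[C@@H](OC)CC[C@]21C | intermediate
15 | isopropoxymethylidene ketone, (E)-6-(isopropoxymethylidene) derivative of 4 | O=C1/C(=C/OC(C)C)CC[C@@H]2O[C@@H](OC)CC[C@]21C | intermediate
16 | alkyllithium, lithium alkoxide of 13 with C12–Li in place of C12–SPh | [Li]CC[C@]1(O[Li])[C@@H](C)CC[C@@H]2OC(C)(C)[C@H](O[Si](C)(C)C(C)(C)C)CC[C@]21C | intermediate (not isolated)
17 | carbinol adduct, tertiary allylic alcohol at C11 (either epimer) bearing the C12–C12' linker and the isopropoxymethylidene group at C10 | CC(C)O/C=C1\CC[C@@H]2O[C@@H](OC)CC[C@@]2(C)C1(O)CC[C@]1(O)[C@@H](C)CC[C@@H]2OC(C)(C)[C@H](O[Si](C)(C)C(C)(C)C)CC[C@]21C | intermediate (not isolated)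
18 | enal, C10 formyl on a C10=C11 tetrasubstituted alkene; C11 linked through C12–C12' to the C11' carbinol of the silylated ring A/B unit; O7/C3 as the methyl acetal | O=CC1=C(CC[C@]2(O)[C@@H](C)CC[C@@H]3OC(C)(C)[C@H](O[Si](C)(C)C(C)(C)C)CC[C@]32C)[C@]2(C)CC[C@H](OC)O[C@H]2CC1 | intermediate
19 | allylic alcohol, C10–CH2OH analogue of 18 | OCC1=C(CC[C@]2(O)[C@@H](C)CC[C@@H]3OC(C)(C)[C@H](O[Si](C)(C)C(C)(C)C)CC[C@]32C)[C@]2(C)CC[C@H](OC)O[C@H]2CC1 | intermediate
20 | allylic diazene, C10–CH2–N=NH analogue of 19 | N=NCC1=C(CC[C@]2(O)[C@@H](C)CC[C@@H]3OC(C)(C)[C@H](O[Si](C)(C)C(C)(C)C)CC[C@]32C)[C@]2(C)CC[C@H](OC)O[C@H]2CC1 | intermediate (not isolated)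
21 | coupled methylidene acetal, C10=CH2, C11–H anti to the C6 methyl (11R), linker equatorial; methyl acetal on the ring C side, silyl ether on ring A | C=C1CC[C@@H]2O[C@@H](OC)CC[C@@]2(C)[C@@H]1CC[C@]1(O)[C@@H](C)CC[C@@H]2OC(C)(C)[C@H](O[Si](C)(C)C(C)(C)C)CC[C@]21C | intermediate
22 | coupled alcohol, 21 with free C3' hydroxyl | C=C1CC[C@@H]2O[C@@H](OC)CC[C@@]2(C)[C@@H]1CC[C@]1(O)[C@@H](C)CC[C@@H]2OC(C)(C)[C@H](O)CC[C@]21C | intermediate
23 | coupled ketone acetal, 22 oxidised to the C3' ketone (ring A complete) | C=C1CC[C@@H]2O[C@@H](OC)CC[C@@]2(C)[C@@H]1CC[C@]1(O)[C@@H](C)CC[C@@H]2OC(C)(C)C(=O)CC[C@]21C | intermediate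
24 | coupled lactol, 23 with OH in place of OCH3 (both anomers) | C=C1CC[C@@H]2OC(O)CC[C@@]2(C)[C@@H]1CC[C@]1(O)[C@@H](C)CC[C@@H]2OC(C)(C)C(=O)CC[C@]21C | intermediate
25 | alkene diol, rings A, B and C complete; C7–OH free, C6 carries CH2CH2CH=C(CH3)2 | C=C1CC[C@H](O)[C@@](C)(CCC=C(C)C)[C@@H]1CC[C@]1(O)[C@@H](C)CC[C@@H]2OC(C)(C)C(=O)CC[C@]21C | intermediate
26 | epoxy diol, (3R)-2,3-epoxide of 25 | C=C1CC[C@H](O)[C@@](C)(CC[C@H]2OC2(C)C)[C@@H]1CC[C@]1(O)[C@@H](C)CC[C@@H]2OC(C)(C)C(=O)CC[C@]21C | intermediate (not isolated)
27 | (3R)-alcohol with all four rings | C=C1CC[C@@H]2OC(C)(C)[C@H](O)CC[C@@]2(C)[C@@H]1CC[C@]1(O)[C@@H](C)CC[C@@H]2OC(C)(C)C(=O)CC[C@]21C | intermediate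
28 | target (3R,6S,7S,11R,6'R,7'S,10'S,11'S) | C=C1CC[C@@H]2OC(C)(C)[C@H](OC(C)=O)CC[C@@]2(C)[C@@H]1CC[C@]1(O)[C@@H](C)CC[C@@H]2OC(C)(C)C(=O)CC[C@]21C | target

**Step count and risks**

Total step count: 22. Longest linear sequence: 20 steps (steps 1–11, then 14–22).

Step 21 (key step). What may go wrong: the C7 hydroxyl may attack the secondary epoxide carbon C3 (6-exo-tet closure to a tetrahydropyranyl carbinol) in competition with the tertiary carbon C2, and the dioxirane may also oxidise the C10 methylidene group. Fallback: recast the tertiary carbon as the exo terminus of a transposed epoxide, so that ring size and charge stabilisation point the same way. It sets out from epoxy diol 26, isolated after the epoxidation stage. Et2Al(2,2,6,6-tetramethylpiperidide) in toluene at 0 °C should isomerise the epoxide to the (3R)-isopropenyl carbinol F1 with C3 untouched. VO(acac)2/t-BuOOH then epoxidises only the allylic-alcohol alkene to give the epoxy alcohol F2. CSA should close ring D by 7-exo opening at the tertiary carbon C2 to give the hydroxymethyl oxepane F3, whose C2 configuration is irrelevant. I2/PPh3/imidazole converts the primary alcohol into the iodide F4, and Bu3SnH/AIBN removes the iodine, which returns the route to 27.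

Step 14. What may go wrong: proton transfer to the dianionic alkyllithium, incomplete C–S cleavage, or conjugate addition–elimination at the alkoxymethylidene carbon instead of 1,2-addition to the hindered ketone. Fallback: reverse the polarity of the union so that the ring C fragment is the nucleophile and epoxide 12 the electrophile. It sets out from 15. LiCH2SO2Ph (from CH3SO2Ph and n-BuLi) adds to give the carbinol F5, and acid work-up gives the enal sulfone F6. NaBH4/CeCl3 gives the allylic alcohol sulfone F7. The conditions of step 16 convert it through the diazene F8 into the methylidene sulfone F9. Its lithio derivative (n-BuLi, THF, −78 °C) opens epoxide 12 at the CH2 carbon with BF3·OEt2 to give the hydroxy sulfone F10. Na(Hg)/Na2HPO4 in MeOH removes the sulfonyl group, which returns the route to 21.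

Step 16. What may go wrong: the Mitsunobu displacement at the crowded allylic carbinol may be slower than decomposition of the sulfonylhydrazide, or hydrogen may be transferred to the face of C11 syn to the C6 methyl. Fallback: deliver the C11 hydrogen from a metal instead of from a diazene. It sets out from 19. Formic acetic anhydride/pyridine gives the allylic formate F11. Pd(OAc)2/n-Bu3P in THF should form the π-allyl complex on the face anti to the C6 methyl and transfer hydride from the metal to the more substituted terminus C11 with loss of CO2 (formate hydrogenolysis of the Tsuji type, which gives the less substituted alkene), returning the route to 21.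

**Further compounds**

F1 | step 21 | (3R)-isopropenyl carbinol, 26 with CH(OH)–C(CH3)=CH2 in place of the epoxide | C=C1CC[C@H](O)[C@@](C)(CC[C@@H](O)C(C)=C)[C@@H]1CC[C@]1(O)[C@@H](C)CC[C@@H]2OC(C)(C)C(=O)CC[C@]21C
F2 | step 21 | epoxy alcohol, F1 with the isopropenyl group epoxidised (2-methyloxiran-2-yl, either epimer) | C=C1CC[C@H](O)[C@@](C)(CC[C@@H](O)C2(C)CO2)[C@@H]1CC[C@]1(O)[C@@H](C)CC[C@@H]2OC(C)(C)C(=O)CC[C@]21C
F3 | step 21 | hydroxymethyl oxepane, 27 with one C2 methyl replaced by CH2OH (either C2 epimer) | C=C1CC[C@@H]2OC(C)(CO)[C@H](O)CC[C@@]2(C)[C@@H]1CC[C@]1(O)[C@@H](C)CC[C@@H]2OC(C)(C)C(=O)CC[C@]21C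
F4 | step 21 | iodide, F3 with CH2I in place of CH2OH | C=C1CC[C@@H]2OC(C)(CI)[C@H](O)CC[C@@]2(C)[C@@H]1CC[C@]1(O)[C@@H](C)CC[C@@H]2OC(C)(C)C(=O)CC[C@]21C
F5 | step 14 | carbinol, 1,2-adduct of LiCH2SO2Ph to 15 (tertiary alcohol at C11, either epimer) | CC(C)O/C=C1\CC[C@@H]2O[C@@H](OC)CC[C@@]2(C)C1(O)CS(=O)(=O)c1ccccc1
F6 | step 14 | enal sulfone, C10 formyl, C10=C11, C11–CH2SO2Ph, methyl acetal as in 4 | O=CC1=C(CS(=O)(=O)c2ccccc2)[C@]2(C)CC[C@H](OC)O[C@H]2CC1
F7 | step 14 | allylic alcohol sulfone, C10–CH2OH analogue of F6 | OCC1=C(CS(=O)(=O)c2ccccc2)[C@]2(C)CC[C@H](OC)O[C@H]2CC1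
F8 | step 14 | diazene, C10–CH2–N=NH analogue of F7 | N=NCC1=C(CS(=O)(=O)c2ccccc2)[C@]2(C)CC[C@H](OC)O[C@H]2CC1
F9 | step 14 | methylidene sulfone, C10=CH2, C11–H anti to the C6 methyl, C11–CH2SO2Ph equatorial | C=C1CC[C@@H]2O[C@@H](OC)CC[C@@]2(C)[C@@H]1CS(=O)(=O)c1ccccc1
F10 | step 14 | hydroxy sulfone, 21 carrying a phenylsulfonyl group at C12 (either epimer) | C=C1CC[C@@H]2O[C@@H](OC)CC[C@@]2(C)[C@@H]1C(S(=O)(=O)c1ccccc1)C[C@]1(O)[C@@H](C)CC[C@@H]2OC(C)(C)[C@H](O[Si](C)(C)C(C)(C)C)CC[C@]21C
F11 | step 16 | allylic formate, O-formyl derivative of 19 | O=COCC1=C(CC[C@]2(O)[C@@H](C)CC[C@@H]3OC(C)(C)[C@H](O[Si](C)(C)C(C)(C)C)CC[C@]32C)[C@]2(C)CC[C@H](OC)O[C@H]2CC1
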